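The readings were generated by integration on assumed constants.

Count the solid substrate first, then the partner.

all flasks: solid substrate 0.25 M

| flask | partner | protic impurity | remark | time |
|---|---|---|---|---|
| summer | 0.012 M | 0.050 M | run made earlier |  |
| noon | 0.19 M | 0.050 M | run made earlier |  |
| violet | 0.0150 M | 0.0500 M |  | 6.0 min |
| green | 0.0300 M | 0.0500 M |  | 6.0 min |
| red | 0.0600 M | 0.0500 M |  | 6.0 min |
| grey | 0.120 M | 0.0500 M |  | 6.0 min |
| teal | 0.250 M | 0.0500 M |  | 6.0 min |

- summer (time / min: target / %, solid substrate / %): 0.500: 4.2, 68.8; 1.33: 2.8, 67.1; 2.50: 3.8, 66.3; 4.00: 0.3, 64.0
- noon (time / min: target / %, solid substrate / %): 0.500: 38.8, 38.7; 1.33: 72.2, 0; 2.50: 74.1, 0.9; 4.00: 74.4, 0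

(scatter of a reading: 1 percentage point)

- amount of target at the end, in percent of the solid substrate charged for violet, green, red, grey, teal, in this order
- the course of these numbers from the first flask to the last (rises all the way / hardly changes / falls all the way / rises, then falls / falls, then rises)

- at the start none of the solid substrate is in solution
- a reading or a percentage of target counts all its forms, free or not
- "hardly changes" means that all values lie within two and a half points (for a concentration: within two and a half percent of the largest)

What takes the solid substrate? By the first summer reading 31.2% of it has gone, yet the partner accounts for 4.80% and the impurity, at one mole for one, for 20.0%. I read the impurity as consuming solid substrate, and the remaining 6.40% as having gone into solution.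

What does leftover solid do to the target? Between the first and last summer readings the target drops 3.9 percentage points and the solid 4.8 points, equal within the scatter, while in the noon run, with the solid read at 0%, the target stays flat. So I take it that one solid substrate destroys one target.

For violet, 0.185 M remains once impurity and partner have taken their share; call this the spare solid substrate. I take the dissolved part, 0.0160 M by that reading, to leave the target alone, so the end state is the partner less whatever of the spare exceeds the dissolved part, if that is positive. The noon run has a spare of 0.0100 M, less than the dissolved part, which gives the whole partner, 76.0%, against a last reading of 74.4%.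

In red the spare is 0.140 M, and even without the dissolved part it is more than its partner, so red heads for no target, and violet and green lie further that way. Grey, with 0.0800 M, heads for 22.4%. Teal's spare is −0.0500 M, so solid substrate is the limiting reagent and the ceiling is 80.0%.

How fast? The summer solid loss against the mean target reads as a target half-life of 1.40 min, shorter than the 6.0 min allowed. I therefore expect about 0.309% for violet, 0.619% for green and 1.24% for red, grey somewhere above its end state, and teal near its ceiling.

The forecast, holding that the impurity “clearly doesn't consume partner mole for mole”, says 3.9%, 10%, 22%, 46% and 94%, well above my figures for the first flasks, and rises all the way, as I do.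

The flasks give 1.42%, 3.42%, 9.79%, 38.6% and 76.4%: the course rises all the way.

    dissolved substrate + partner → target (k = 9.70 M⁻¹ s⁻¹)
    partner ⇌ dormant form (K = 0.750, k = 0.300 s⁻¹)
    solid substrate ⇌ dissolved substrate, rate k3*(cs3 - [dissolved substrate]) while solid is left; crystals form when [dissolved substrate] > cs3 (solubility = 17.0 mM, k = 0.280 s⁻¹)
    solid product ⇌ target, rate k4*(cs4 - [target]) while solid is left; crystals form when [target] > cs4 (solubility = 45.0 mM, k = 3.10 s⁻¹)
    solid substrate + target → side product (k = 0.0260 M⁻¹ s⁻¹)
    solid substrate + protic impurity → quenched substrate (k = 0.690 M⁻¹ s⁻¹)

Red holds more target than my figure, yet after 60.0 min it is down to 0.0350%, and its spare less its partner, 32.0% of the charge, stands there as 25.2% solid substrate plus 6.80% dissolved substrate. Teal's spare is negative by 0.0500 M, and the partner left at the end, 0.0309 M free plus 0.0232 M dormant form, comes to 0.0540 M.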